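**Retrosynthetic overview**

1. Rings are lettered A–F from the 2,4,6-trihydroxyphenoxy end to the 3,4,5-trihydroxyphenoxy end. The target (fifteen OH groups, no stereocentre) is released last from its pentadecamethyl ether by cleavage of every O–Me bond.
2. The ether between the ring C oxygen (on C4) and ring D C1 is cut next by copper-mediated arylation, giving a ring A–B–C phenol and a ring D–E–F aryl bromide.
3. Feature used: the bridging oxygen on ring A C1 and the one on ring B C4 each sit between two oxygen-bearing carbons of their own ring and are bonded to C1 of the next ring, para to that ring's own flanked oxygen (a head-to-tail 2,6-dioxygenated 1,4-phenylene oxide repeat). Both bonds, O–C1 of ring B and O–C1 of ring C, are therefore made in one oxidative, decarboxylative coupling of 2,4,6-trimethoxyphenol with two molecules of syringic acid.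
4. Ring D–E–F bromide: the O–C2 bond of ring D comes from an iodide-selective Ullmann coupling of a ring E–F phenol with 1-bromo-2-iodo-3,4,5-trimethoxybenzene. The ring E–F phenol comes from Ullmann coupling of 3,4,5-trimethoxyphenol with 4-bromo-3,5-dimethoxybenzaldehyde, then Baeyer–Villiger oxidation.
5. No ring is constructed; all six benzene rings are bought and joined in the order A→B→C (key step), F→E→D, then C–D.

Key step: step 1

Assumption: 2,4,6-trimethoxyphenol, 4-bromo-3,5-dimethoxybenzaldehyde and 5-bromo-1,2,3-trimethoxybenzene are treated as purchasable catalogue compounds.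

**Route**

Step 1
Reactants: 1 2,4,6-trimethoxyphenol; 2 syringic acid (4-hydroxy-3,5-dimethoxybenzoic acid, 2.0 equiv)
Product: 4 4-[2,6-dimethoxy-4-(2,4,6-trimethoxyphenoxy)phenoxy]-2,6-dimethoxyphenol (ring A–B–C phenol), via ring A–B phenol 3 (not isolated)
Conditions: CuCl (20 mol%), pyridine/MeCN (1:3), O2 (1 atm), 4 Å MS, 25 °C; 2 in pyridine added by syringe pump over 10 h; aq. NH4Cl work-up, NaHCO3 wash, chromatography
Reagents that add atoms: none
Why: Proposed new method: CuCl, pyridine and O2 generate a divalent copper–amine oxidant that turns 1 and 2 into phenoxyl radicals; the oxygen of the ring A radical, whose own ortho and para carbons all carry methoxy groups, bonds to C1 of the syringate radical, and the 4-aryloxy-4-carboxycyclohexa-2,5-dienone so formed rearomatises by loss of CO2 to phenol 3, a new 2,6-dimethoxyphenol that repeats the event with the second equivalent of 2 to give 4. The closest known reactions are the CuCl–amine–O2 oxidative C–O polymerisation of 2,6-disubstituted phenols and the oxidase-mediated decarboxylative polymerisation of syringic acid to poly(2,6-dimethoxy-1,4-phenylene oxide); untested are the cross-coupling onto a capping phenol, copper catalysis in the presence of a free carboxylic acid (met here by pyridine as co-solvent and slow addition of 2, so that carboxylate never outweighs the amine at the metal) and the stop at two units. No ring is closed and no stereocentre is formed. Regioselectivity for O-to-C1 bonding is secured by the substrate, because every position ortho or para to a phenolic oxygen is substituted and only the adduct at the carboxyl-bearing carbon can become aromatic again, by decarboxylation, whereas adducts at methoxy- or aryloxy-bearing para carbons are quinone ketals that dissociate back. Cross- over homo-coupling is favoured because 1 and its descendants can act only as oxygen donors and persist while 2 is kept at low stationary concentration; chains begun by 2 instead keep a carboxyl tail and are removed with aqueous NaHCO3. Chain length is set only by the 1:2 stoichiometry, so 4 should be separated by chromatography from the shorter phenol 3 (to be resubmitted with one equivalent of 2) and from longer homologues, and the 4 Å sieves are included to suppress hydrolytic over-oxidation of the ring A phenol to 2,6-dimethoxy-1,4-benzoquinone.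

Step 2
Reactants: 5 3,4,5-trimethoxyphenol; 6 4-bromo-3,5-dimethoxybenzaldehyde
Product: 7 3,5-dimethoxy-4-(3,4,5-trimethoxyphenoxy)benzaldehyde (ring E–F aldehyde)
Conditions: CuI (10 mol%), N,N-dimethylglycine·HCl (30 mol%), Cs2CO3 (2 equiv), 1,4-dioxane, 100 °C
Reagents that add atoms: none
Why: Ullmann diaryl ether synthesis in which the unhindered, electron-rich phenolate of 5 couples with the bromide of 6, whose reaction with monovalent copper is assisted by the para-formyl group despite the two flanking methoxy groups.

Step 3
Reactants: 7 3,5-dimethoxy-4-(3,4,5-trimethoxyphenoxy)benzaldehyde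
Product: 9 3,5-dimethoxy-4-(3,4,5-trimethoxyphenoxy)phenol (ring E–F phenol), via aryl formate 8 (not isolated)
Conditions: mCPBA, CH2Cl2, 0 → 25 °C; then K2CO3 (cat.), MeOH, 25 °C
Reagents that add atoms: mCPBA (3-chloroperbenzoic acid), O=C(OO)c1cccc(Cl)c1
Why: Baeyer–Villiger (Dakin-type) oxidation in which the para-aryloxy-substituted aryl group migrates in preference to hydride to give formate 8, whose methanolysis frees the phenol on ring E C1.

Step 4
Reactants: 10 5-bromo-1,2,3-trimethoxybenzene
Product: 11 1-bromo-2-iodo-3,4,5-trimethoxybenzene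
Conditions: NIS (1.05 equiv), TFA (10 mol%), MeCN, 25 °C
Reagents that add atoms: N-iodosuccinimide, O=C1CCC(=O)N1I
Why: Electrophilic aromatic iodination; the two open positions of 10 are equivalent and each is ortho and para to methoxy groups, so one equivalent of acid-activated NIS should give a single mono-iodide with iodine next to bromine.

Step 5
Reactants: 9 3,5-dimethoxy-4-(3,4,5-trimethoxyphenoxy)phenol; 11 1-bromo-2-iodo-3,4,5-trimethoxybenzene (1.5 equiv)
Product: 12 1-bromo-2-[3,5-dimethoxy-4-(3,4,5-trimethoxyphenoxy)phenoxy]-3,4,5-trimethoxybenzene (ring D–E–F bromide)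
Conditions: CuI (10 mol%), picolinic acid (20 mol%), K3PO4 (2 equiv), DMSO, 80 °C
Reagents that add atoms: none
Why: Chemoselective Ullmann etherification; copper reacts with the weaker carbon–iodine bond much faster than with carbon–bromine (the behaviour known for 1-bromo-2-iodobenzene with phenols), and the unhindered phenolate of 9, the excess of 11 and the moderate temperature should leave the bromide in place.

Step 6
Reactants: 4 ring A–B–C phenol; 12 ring D–E–F bromide (1.2 equiv)
Product: 13 pentadecamethyl ether of the target (all fifteen hydroxyl groups as OMe)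
Conditions: CuI (30 mol%), picolinic acid (60 mol%), K3PO4 (2 equiv), DMSO, 110 °C, argon
Reagents that add atoms: none
Why: Ullmann etherification under CuI–picolinic acid conditions suited to hindered diaryl ethers; the 2,6-dimethoxyphenolate of 4 displaces the only carbon–halogen bond present, and every other group is an inert aryl methyl or diaryl ether.

Step 7
Reactants: 13 pentadecamethyl ether
Product: 14 CNP0175585.0 (target)
Conditions: BBr3 (30 equiv), CH2Cl2, −78 → 25 °C, argon; then ice-water; Sephadex LH-20 (MeOH)
Reagents that add atoms: none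
Why: Lewis-acid ether cleavage; BBr3 complexes each methoxy oxygen and bromide attacks the methyl carbon (SN2), while the diaryl ether bonds offer no sp3 carbon and should survive, and exclusion of air protects the pyrogallol-type rings of the product.

**Compound list**

1 | 2,4,6-trimethoxyphenol | COc1cc(OC)c(O)c(OC)c1 | starting material
2 | syringic acid (4-hydroxy-3,5-dimethoxybenzoic acid) | COc1cc(C(=O)O)cc(OC)c1O | starting material
3 | 2,6-dimethoxy-4-(2,4,6-trimethoxyphenoxy)phenol (ring A–B phenol) | COc1cc(OC)c(Oc2cc(OC)c(O)c(OC)c2)c(OC)c1 | intermediate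
4 | 4-[2,6-dimethoxy-4-(2,4,6-trimethoxyphenoxy)phenoxy]-2,6-dimethoxyphenol (ring A–B–C phenol) | COc1cc(OC)c(Oc2cc(OC)c(Oc3cc(OC)c(O)c(OC)c3)c(OC)c2)c(OC)c1 | intermediate
5 | 3,4,5-trimethoxyphenol | COc1cc(O)cc(OC)c1OC | starting material
6 | 4-bromo-3,5-dimethoxybenzaldehyde | COc1cc(C=O)cc(OC)c1Br | starting material
7 | 3,5-dimethoxy-4-(3,4,5-trimethoxyphenoxy)benzaldehyde (ring E–F aldehyde) | COc1cc(C=O)cc(OC)c1Oc1cc(OC)c(OC)c(OC)c1 | intermediate
8 | 3,5-dimethoxy-4-(3,4,5-trimethoxyphenoxy)phenyl formate | COc1cc(OC=O)cc(OC)c1Oc1cc(OC)c(OC)c(OC)c1 | intermediate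
9 | 3,5-dimethoxy-4-(3,4,5-trimethoxyphenoxy)phenol (ring E–F phenol) | COc1cc(O)cc(OC)c1Oc1cc(OC)c(OC)c(OC)c1 | intermediate
10 | 5-bromo-1,2,3-trimethoxybenzene | COc1cc(Br)cc(OC)c1OC | starting material
11 | 1-bromo-2-iodo-3,4,5-trimethoxybenzene | COc1cc(Br)c(I)c(OC)c1OC | intermediate
12 | 1-bromo-2-[3,5-dimethoxy-4-(3,4,5-trimethoxyphenoxy)phenoxy]-3,4,5-trimethoxybenzene (ring D–E–F bromide) | COc1cc(Br)c(Oc2cc(OC)c(Oc3cc(OC)c(OC)c(OC)c3)c(OC)c2)c(OC)c1OC | intermediate
13 | 1-{4-[2,6-dimethoxy-4-(2,4,6-trimethoxyphenoxy)phenoxy]-2,6-dimethoxyphenoxy}-2-[3,5-dimethoxy-4-(3,4,5-trimethoxyphenoxy)phenoxy]-3,4,5-trimethoxybenzene (pentadecamethyl ether of 14) | COc1cc(OC)c(Oc2cc(OC)c(Oc3cc(OC)c(Oc4cc(OC)c(OC)c(OC)c4Oc4cc(OC)c(Oc5cc(OC)c(OC)c(OC)c5)c(OC)c4)c(OC)c3)c(OC)c2)c(OC)c1 | intermediate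
14 | CNP0175585.0, the compound 13 with all fifteen OMe groups as OH (rings A–F) | Oc1cc(O)c(Oc2cc(O)c(Oc3cc(O)c(Oc4cc(O)c(O)c(O)c4Oc4cc(O)c(Oc5cc(O)c(O)c(O)c5)c(O)c4)c(O)c3)c(O)c2)c(O)c1 | target

**Step count**

Total steps: 7. Longest linear sequence: 5 steps (steps 2, 3, 5, 6, 7).

**Steps most likely to fail**

Step 1 (carries the proposed new method). Chain growth is statistical and may spread the material over several chain lengths. The ring A phenol may be over-oxidised before it is capped. Carboxylate binding may shut down copper turnover. The fallback sets out from 1 and rejoins the route at 4, adding rings B and C one at a time by known chemistry. Phenol 1 would undergo Ullmann etherification with purchased 4-bromo-2,6-dimethoxybenzaldehyde (COc1cc(Br)cc(OC)c1C=O; CuI, picolinic acid, K3PO4, DMSO, 90 °C) to give 2,6-dimethoxy-4-(2,4,6-trimethoxyphenoxy)benzaldehyde F1. Baeyer–Villiger oxidation (mCPBA, CH2Cl2) would give 2,6-dimethoxy-4-(2,4,6-trimethoxyphenoxy)phenyl formate F2, and methanolysis (K2CO3, MeOH) would give phenol 3, isolated in this variant. A second round with the same bromoaldehyde would give 4-[2,6-dimethoxy-4-(2,4,6-trimethoxyphenoxy)phenoxy]-2,6-dimethoxybenzaldehyde F3, then 4-[2,6-dimethoxy-4-(2,4,6-trimethoxyphenoxy)phenoxy]-2,6-dimethoxyphenyl formate F4, and after methanolysis phenol 4.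

Step 6. Both partners are hindered, so copper insertion at the ortho-aryloxy bromide may be slow, and hydrodebromination or oxidation of the phenolate may take over. The fallback sets out from 4 and rejoins the route at 13. It reverses the order of ether formation at ring D so that each coupling pairs one hindered with one unhindered partner. Purchased 5-iodo-1,2,3-trimethoxybenzene (COc1cc(I)cc(OC)c1OC) would be brominated with NBS in MeCN to 2-bromo-1-iodo-3,4,5-trimethoxybenzene F5. Phenol 4 would then be arylated selectively at the carbon–iodine bond of F5, which lies next to a ring hydrogen (CuI, picolinic acid, K3PO4, DMSO, 90 °C), to give 2-bromo-1-{4-[2,6-dimethoxy-4-(2,4,6-trimethoxyphenoxy)phenoxy]-2,6-dimethoxyphenoxy}-3,4,5-trimethoxybenzene (ring A–B–C–D bromide) F6. The unhindered phenol 9 would then displace the bromide of F6 with the same catalyst at 110 °C to give 13.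

Step 7. Cleavage of fifteen ethers may stop at partly methylated species, and the free polyphenol may be lost to air oxidation during isolation. The fallback sets out from 13 and rejoins the route at 14. The crude material from BBr3 treatment would not be isolated as the phenol but acetylated at once (Ac2O, pyridine, DMAP) to the pentadecaacetate of 14 F7. F7 should be stable to air and silica, so under-demethylated material can be separated and returned to BBr3. Methanolysis of pure F7 under argon (HCl cat., MeOH, 25 °C) would then release 14 with only volatile co-products.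

**Further compounds**

F1 | step 1 | 2,6-dimethoxy-4-(2,4,6-trimethoxyphenoxy)benzaldehyde | COc1cc(OC)c(Oc2cc(OC)c(C=O)c(OC)c2)c(OC)c1
F2 | step 1 | 2,6-dimethoxy-4-(2,4,6-trimethoxyphenoxy)phenyl formate | COc1cc(OC)c(Oc2cc(OC)c(OC=O)c(OC)c2)c(OC)c1
F3 | step 1 | 4-[2,6-dimethoxy-4-(2,4,6-trimethoxyphenoxy)phenoxy]-2,6-dimethoxybenzaldehyde | COc1cc(OC)c(Oc2cc(OC)c(Oc3cc(OC)c(C=O)c(OC)c3)c(OC)c2)c(OC)c1
F4 | step 1 | 4-[2,6-dimethoxy-4-(2,4,6-trimethoxyphenoxy)phenoxy]-2,6-dimethoxyphenyl formate | COc1cc(OC)c(Oc2cc(OC)c(Oc3cc(OC)c(OC=O)c(OC)c3)c(OC)c2)c(OC)c1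
F5 | step 6 | 2-bromo-1-iodo-3,4,5-trimethoxybenzene | COc1cc(I)c(Br)c(OC)c1OC
F6 | step 6 | 2-bromo-1-{4-[2,6-dimethoxy-4-(2,4,6-trimethoxyphenoxy)phenoxy]-2,6-dimethoxyphenoxy}-3,4,5-trimethoxybenzene (ring A–B–C–D bromide) | COc1cc(OC)c(Oc2cc(OC)c(Oc3cc(OC)c(Oc4cc(OC)c(OC)c(OC)c4Br)c(OC)c3)c(OC)c2)c(OC)c1
F7 | step 7 | pentadecaacetate of 14 (all fifteen hydroxyl groups as OAc) | CC(=O)Oc1cc(OC(C)=O)c(Oc2cc(OC(C)=O)c(Oc3cc(OC(C)=O)c(Oc4cc(OC(C)=O)c(OC(C)=O)c(OC(C)=O)c4Oc4cc(OC(C)=O)c(Oc5cc(OC(C)=O)c(OC(C)=O)c(OC(C)=O)c5)c(OC(C)=O)c4)c(OC(C)=O)c3)c(OC(C)=O)c2)c(OC(C)=O)c1
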